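The data were computed with constants of no real substance, noise included.

1. The vessel is closed, stirred and isothermal. Gas enters the solution toward 200 mM, and the flasks differ in their charge of starting complex.

in all of them: gas 200 mM (held)
- north: starting complex 0.33 M; run made earlier
- epsilon: starting complex 0.30 M; time 30 min
- alpha: starting complex 0.60 M; time 30 min
- gamma: starting complex 1.2 M; time 30 min
- theta: starting complex 2.5 M; time 30 min

- north (time / min: complex with one exchanged / %, starting complex / %): 0.833: 0.5, 100.0; 1.33: 0.7, 100.4; 2.50: 2.7, 97.2; 4.00: 5.9, 93.3; 6.00: 10.6, 87.0; 10.0: 19.3, 75.7

(each reading ± 1 percentage point)

- at the start none of the gas is in solution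
- a reading or a percentage of complex with one exchanged counts all its forms, free or not
- "hardly changes" means that all values lie within two and a half points (for a concentration: within two and a half percent of the largest)

- amount of complex with one exchanged at the end, in percent of the starting complex charged for epsilon, alpha, gamma, theta, in this order
- the course of these numbers from the first flask to the last (falls, then rises / hardly changes / rises all the way / falls all the way / rises, then falls)

2. I count turnovers. In north, starting complex falls from 93.3% at 4.00 min to 75.7% at 10.0 min, so I read a pace of 0.0348 min⁻¹, pseudo-first-order while dissolved gas stays steady. Over 30 min that makes 1.05 turnovers; a turnover count is this pace times the time, the number of e-foldings of starting complex. By my reckoning, that count leaves 35.2% of the starting complex.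

3. Time: by hand, more time means more turnovers. But the two columns of north add up to 95.0% at 10.0 min, a reading with the scatter above, so some product may be going on to something else.

4. Charge: by hand, if the pace does not depend on the charge, the percentage stays the same from flask to flask while gas keeps up. Yet theta asks for more gas per minute than epsilon. As a rough upper reckoning of demand, north's pace applied to the full charge for the whole time asks for 1.57 saturated solutions' worth of gas in epsilon and 13.1 in theta.

5. So I expect a row below 64.8%, sinking toward theta. I reckon no row of my own. The forecast says 50%, 47%, 43%, 38%, so falls all the way, holding that “gas transfer cannot keep up in concentrated flasks”.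

6. The flasks give 37.0%, 46.9%, 43.3%, 30.7%, so the course is: rises, then falls, turning at 0.68 M.

    crystals ⇌ complex with one exchanged, rate k1*(cs1 - [complex with one exchanged]) while solid is left; crystals form when [complex with one exchanged] > cs1 (solubility = 44.0 mM, k = 0.00830 s⁻¹)
    complex with one exchanged + incoming ligand ⇌ leaving ligand + complex with two exchanged (K = 10.0, k = 0.0130 M⁻¹ s⁻¹)
    starting complex + incoming ligand ⇌ leaving ligand + complex with one exchanged (K = 31.0, k = 0.00590 M⁻¹ s⁻¹)
    gas ⇌ incoming ligand, rate k4*(csat - [incoming ligand]) (kL = 0.00310 s⁻¹)

The forecast's first point stands 13 percentage points above epsilon's result, and at the end complex with two exchanged stands at 33.6% in epsilon, against 1.82% in theta. Counted again, the 29.4% of starting complex left in epsilon is 1.22 turnovers, against my 1.05. The 67.5% left in theta is 0.393 turnovers, with incoming ligand at 0.0471 M.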